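**Retrosynthetic overview**
1. The N-oxide oxygen is removed first (peracid oxidation is the last forward step), then the C3 methyl ether is cut back to the 3-pyridinol.
2. Feature: in the pyridine ring, N1–C2(CH3)–C3(O) is the N–Cα(CH3)–CO unit of alanine. The run C8a–C8–C7–C6–C5–C4a–C4(OMe) is the seven-carbon backbone of a 5-substituted 7-methoxyhept-6-enoic acid. Joined as a 2-alkyl-5-methoxy-4-methyloxazole, the two pieces lack only the C4a–C8a and C3–C4 bonds, and one intramolecular oxazole–alkene [4+2] addition forms both.
3. The enol ether acid comes from Wittig methoxymethylenation of an aldehyde acid. That acid comes from ozonolysis of a cyclohexenyl silyl ether, made by catalytic asymmetric conjugate addition of 5-phenylpentylmagnesium bromide to cyclohexenone, which sets C5.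
4. Ring order: a sacrificial cyclohexene ring is built and then cut, the oxazole follows, and the carbocycle and pyridine ring close together.

Key step: step 7

Assumption: the sense of induction of the ferrocenyl diphosphine is not predicted here. The ligand enantiomer used is the one that gives the R ketone when an aliquot of the silyl enol ether is hydrolysed and analysed by chiral chromatography and by comparison of rotation with homologous 3-alkylcyclohexanones.

Step 1
Reactants: 1 (5-bromopentyl)benzene
Product: 2 5-phenylpentylmagnesium bromide (titrated Et2O solution)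
Conditions: Mg turnings, I2 (crystal), Et2O, gentle reflux, slow addition of 1
Reagents that add atoms: magnesium, [Mg]
Why: Grignard formation by magnesium insertion into a primary alkyl bromide, with slow addition to hold back Wurtz coupling and with a remote phenyl ring that is inert.

Step 2
Reactants: 2 5-phenylpentylmagnesium bromide; 3 cyclohex-2-en-1-one
Product: 5 (R)-trimethyl{[3-(5-phenylpentyl)cyclohex-1-en-1-yl]oxy}silane, via bromomagnesium enolate 4 (not isolated)
Conditions: CuCl (5 mol %), 1-{(dimethylamino)[2-(diphenylphosphanyl)phenyl]methyl}-2-(diphenylphosphanyl)ferrocene (TaniaPhos ligand, 6 mol %), Et2O, 0 °C, slow addition of 2; then Me3SiCl, Et3N, DMPU, 0 °C to rt; cold aq NaHCO3, pentane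
Reagents that add atoms: chlorotrimethylsilane, C[Si](C)(C)Cl
Why: Copper-catalysed asymmetric conjugate addition of a primary alkyl Grignard reagent to a cyclic enone, in which the chiral diphosphine–copper complex selects the enone face and so sets C3 as R, gives enolate 4 with its double bond toward the new centre, and silylation only after the enone is consumed (so that Me3SiCl cannot speed an unselective background addition) locks that regiochemistry into 5.

Step 3
Reactants: 5 (R)-trimethyl{[3-(5-phenylpentyl)cyclohex-1-en-1-yl]oxy}silane
Product: 7 (5R)-5-formyl-10-phenyldecanoic acid, via methoxy hydroperoxide silyl ester 6 (not isolated)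
Conditions: O3, CH2Cl2–MeOH (5:1), –78 °C, Sudan red 7B as end-point indicator; Me2S, –78 to 0 °C; cold water wash, toluene strip below 20 °C; used crude at once
Reagents that add atoms: ozone, [O-][O+]=O
Why: Ozonolysis of a silyl enol ether, whose electron-rich double bond reacts far faster than the phenyl ring, splits the ring into a silyl ester and a carbonyl oxide that methanol traps as 6, and dimethyl sulfide reduction with methanolysis of the silyl ester releases the aldehyde acid under cold neutral conditions that leave the alpha-branched centre untouched.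

Step 4
Reactants: 7 (5R)-5-formyl-10-phenyldecanoic acid; 8 (methoxymethyl)triphenylphosphonium chloride
Product: 10 (5R)-5-(2-methoxyethenyl)-10-phenyldecanoic acid (E/Z mixture), via methoxymethylidene ylide 9 (not isolated)
Conditions: 8 (3.3 equiv), KN(SiMe3)2 (3.0 equiv), THF, 0 °C; then crude 7 in THF, –78 to –20 °C; NaH2PO4 buffer to pH 5–6, 0 °C, EtOAc
Reagents that add atoms: none
Why: Wittig methoxymethylenation with the preformed non-stabilised ylide, kept free of amide base by a slight excess of 8, should add to the aldehyde at low temperature faster than it enolises it (one equivalent being spent on the carboxylic acid), so the R centre is carried through and the E/Z mixture, whose geometry is erased later, is recovered by mildly acidic buffered extraction.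

Step 5
Reactants: 10 (5R)-5-(2-methoxyethenyl)-10-phenyldecanoic acid; 11 DL-alanine methyl ester hydrochloride
Product: 13 methyl N-[(5R)-5-(2-methoxyethenyl)-10-phenyldecanoyl]alaninate (E/Z mixture; both alanine epimers), via benzotriazol-1-yl ester 12 (not isolated)
Conditions: EDC·HCl (1.3 equiv), HOBt (1.3 equiv), iPr2NEt (3.5 equiv), CH2Cl2, 0 °C to rt
Reagents that add atoms: none
Why: Carbodiimide/HOBt amide coupling through active ester 12 runs in an amine-buffered medium that does not touch the enol ether, and the racemic amino ester suffices because its centre becomes sp2 in the next step.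

Step 6
Reactants: 13 methyl N-[(5R)-5-(2-methoxyethenyl)-10-phenyldecanoyl]alaninate
Product: 14 5-methoxy-2-[(4R)-4-(2-methoxyethenyl)-9-phenylnonyl]-4-methyl-1,3-oxazole
Conditions: PPh3 (2 equiv) and C2Cl6 (2 equiv) premixed, CH2Cl2, 0 °C; Et3N (5 equiv); then 13, 0 °C to rt; Et3N-deactivated silica
Reagents that add atoms: none
Why: Robinson–Gabriel-type cyclodehydration of an N-acyl alpha-amino ester to the 5-alkoxyoxazole with preformed Ph3PCl2 and excess Et3N removes one oxygen as Ph3PO in a basic medium, which spares both the enol ether and the acid-labile alkoxyoxazole and leaves no free halogenating agent to attack the alkene.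

Step 7
Reactants: 14 5-methoxy-2-[(4R)-4-(2-methoxyethenyl)-9-phenylnonyl]-4-methyl-1,3-oxazole
Product: 17 (5R)-4-methoxy-2-methyl-5-(5-phenylpentyl)-5,6,7,8-tetrahydroquinolin-3-ol, via oxa-bridged cycloadduct 15 (not isolated), via ring-opened hemiketal 16 (not isolated)
Conditions: CF3CO2H (0.2 equiv), dry degassed o-dichlorobenzene (0.01 M), sealed tube, 180 °C; aq NaHCO3
Reagents that add atoms: none
Why: Proposed new method: protonation at the oxazole nitrogen turns the 5-methoxyoxazole of 14 into an electron-poor 2-azadiene, so that the nucleophilic enol ether carbon next to the stereocentre bonds to the electrophilic oxazole C2 (the C4a–C8a bond) and the methoxy-bearing carbon bonds to oxazole C5 (the C4–C3 bond) in an inverse-demand and probably asynchronous [4+2] addition that gives the 7-oxa-2-azabicyclo[2.2.1]hept-2-ene 15. The C8a–O bridge bond then breaks with loss of H-4a to give the hemiketal 16, which expels methanol from C3 and tautomerises at C4 to the aromatic pyridinol 17, an irreversible sink that drains the reversible steps before it. The closest known reaction types are the intramolecular oxazole–olefin Diels–Alder (Kondrat'eva) synthesis of cycloalka[b]pyridines, its acid-promoted variants with unactivated alkenes and the 5-alkoxy-4-methyloxazole route to 3-hydroxypyridines, and the untested element is the tethered enol ether as dienophile. The carbocycle (C4a, C5, C6, C7, C8, C8a) closes in the fused, type 1 intramolecular Diels–Alder mode over the four-atom C8–C7–C6–C5 tether (6-exo-trig at oxazole C2 in the stepwise limit), and the pyridine ring closes as the six-membered ring of the [4+2] event itself. The four centres created in 15 (C3, C4, C4a and C8a) depend on enol ether geometry and on endo or exo approach but all become sp2 on aromatisation, so nothing has to control them, while C5 stays sp3, bears no acidic hydrogen and is retained as R. The step needs regiocontrol, which the short tether enforces because the bridged mode is out of reach and which the polarity match reinforces, and chemoselectivity for cycloaddition over protolysis of the enol ether, which a rigorously dry and dilute medium, a substoichiometric acid and the reversibility of methanol addition to the enol ether at this temperature should secure.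

Step 8
Reactants: 17 (5R)-4-methoxy-2-methyl-5-(5-phenylpentyl)-5,6,7,8-tetrahydroquinolin-3-ol
Product: 18 (5R)-3,4-dimethoxy-2-methyl-5-(5-phenylpentyl)-5,6,7,8-tetrahydroquinoline
Conditions: Me3SiCHN2 (2 M in hexanes, 1.5 equiv), iPr2NEt, MeCN–MeOH (9:1), rt
Reagents that add atoms: (trimethylsilyl)diazomethane, C[Si](C)(C)C=[N+]=[N-]
Why: O-Methylation of an acidic 3-hydroxypyridine with a diazomethane equivalent goes by proton transfer and collapse of the ion pair at oxygen, so the doubly flanked ring nitrogen is not quaternised, and any 18 already formed in step 7 by loss of water instead of methanol passes through unchanged.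

Step 9
Reactants: 18 (5R)-3,4-dimethoxy-2-methyl-5-(5-phenylpentyl)-5,6,7,8-tetrahydroquinoline
Product: 19 (5R)-3,4-dimethoxy-2-methyl-5-(5-phenylpentyl)-5,6,7,8-tetrahydroquinoline 1-oxide (target)
Conditions: mCPBA (1.2 equiv), CH2Cl2, 0 °C to rt; aq Na2S2O3, aq K2CO3
Reagents that add atoms: 3-chloroperoxybenzoic acid, O=C(OO)c1cccc(Cl)c1
Why: Peracid N-oxidation of an electron-rich 2,6-dialkylpyridine is the only oxidation open to 18, since no alkene or other oxidisable heteroatom remains and C5 is not involved.

**Compound list**
1 | (5-bromopentyl)benzene | BrCCCCCc1ccccc1 | starting material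
2 | 5-phenylpentylmagnesium bromide | Br[Mg]CCCCCc1ccccc1 | intermediate
3 | cyclohex-2-en-1-one | O=C1C=CCCC1 | starting material
4 | bromomagnesium (R)-3-(5-phenylpentyl)cyclohex-1-en-1-olate | Br[Mg]OC1=C[C@H](CCCCCc2ccccc2)CCC1 | intermediate
5 | (R)-trimethyl{[3-(5-phenylpentyl)cyclohex-1-en-1-yl]oxy}silane | C[Si](C)(C)OC1=C[C@H](CCCCCc2ccccc2)CCC1 | intermediate
6 | trimethylsilyl (5R)-5-[hydroperoxy(methoxy)methyl]-10-phenyldecanoate (both epimers at the peroxy acetal carbon) | COC(OO)[C@H](CCCCCc1ccccc1)CCCC(=O)O[Si](C)(C)C | intermediate
7 | (5R)-5-formyl-10-phenyldecanoic acid | O=C[C@H](CCCCCc1ccccc1)CCCC(=O)O | intermediate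
8 | (methoxymethyl)triphenylphosphonium chloride | COC[P+](c1ccccc1)(c1ccccc1)c1ccccc1.[Cl-] | starting material
9 | (methoxymethylidene)triphenyl-λ5-phosphane | COC=P(c1ccccc1)(c1ccccc1)c1ccccc1 | intermediate
10 | (5R)-5-(2-methoxyethenyl)-10-phenyldecanoic acid, equally (5R)-7-methoxy-5-(5-phenylpentyl)hept-6-enoic acid, E/Z mixture | COC=C[C@H](CCCCCc1ccccc1)CCCC(=O)O | intermediate
11 | DL-alanine methyl ester hydrochloride | COC(=O)C(C)N.Cl | starting material
12 | 1H-benzotriazol-1-yl (5R)-5-(2-methoxyethenyl)-10-phenyldecanoate | COC=C[C@H](CCCCCc1ccccc1)CCCC(=O)On1nnc2ccccc12 | intermediate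
13 | methyl N-[(5R)-5-(2-methoxyethenyl)-10-phenyldecanoyl]alaninate | COC=C[C@H](CCCCCc1ccccc1)CCCC(=O)NC(C)C(=O)OC | intermediate
14 | 5-methoxy-2-[(4R)-4-(2-methoxyethenyl)-9-phenylnonyl]-4-methyl-1,3-oxazole | COC=C[C@H](CCCCCc1ccccc1)CCCc1nc(C)c(OC)o1 | intermediate
15 | (5R)-3,8a-epoxy-3,4-dimethoxy-2-methyl-5-(5-phenylpentyl)-3,4,4a,5,6,7,8,8a-octahydroquinoline (7-oxa-2-azabicyclo[2.2.1]hept-2-ene core, diastereomer mixture at C3, C4, C4a, C8a) | COC1C2[C@H](CCCCCc3ccccc3)CCCC23OC1(OC)C(C)=N3 | intermediate
16 | (5R)-3,4-dimethoxy-2-methyl-5-(5-phenylpentyl)-3,4,5,6,7,8-hexahydroquinolin-3-ol | COC1C(O)(OC)C(C)=NC2=C1[C@H](CCCCCc1ccccc1)CCC2 | intermediate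
17 | (5R)-4-methoxy-2-methyl-5-(5-phenylpentyl)-5,6,7,8-tetrahydroquinolin-3-ol | COc1c(O)c(C)nc2c1[C@H](CCCCCc1ccccc1)CCC2 | intermediate
18 | (5R)-3,4-dimethoxy-2-methyl-5-(5-phenylpentyl)-5,6,7,8-tetrahydroquinoline | COc1c(OC)c(C)nc2c1[C@H](CCCCCc1ccccc1)CCC2 | intermediate
19 | (5R)-3,4-dimethoxy-2-methyl-5-(5-phenylpentyl)-5,6,7,8-tetrahydroquinoline 1-oxide | COc1c(OC)c(C)[n+]([O-])c2c1[C@H](CCCCCc1ccccc1)CCC2 | target

Total step count: 9. Longest linear sequence: 9 steps (1 to 19); 3, 8 and 11 enter as bought materials.

**Steps most likely to fail**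

1. Step 7. What may go wrong:
- The cycloaddition may be too slow, because both partners are electron-rich until the oxazole is protonated and a six-membered carbocycle has to form.
- The basic product may sequester the acid, so that the reaction stalls.
- The enol ether may be lost by protonation followed by demethylation or oligomerisation.
- The adduct may lose methanol across C4–C4a and then extrude acetonitrile instead of opening to the pyridine.

The fallback uses only known reaction types, sets out from 7 and comes back to the route at 17. It keeps the same two-bond disconnection but brings in the C4 oxygen afterwards. Wittig methylenation of 7 (methyltriphenylphosphonium bromide, KN(SiMe3)2, THF, –78 °C) should give (5R)-5-ethenyl-10-phenyldecanoic acid F1. EDC/HOBt coupling with 11 should give methyl N-[(5R)-5-ethenyl-10-phenyldecanoyl]alaninate F2. Classical cyclodehydration (P2O5, CHCl3, reflux), tolerable now that no enol ether is present, should give 2-[(4R)-4-ethenyl-9-phenylnonyl]-5-methoxy-4-methyl-1,3-oxazole F3. The established intramolecular Kondrat'eva reaction of a 5-alkoxyoxazole with an unactivated terminal alkene (o-dichlorobenzene, 180 °C) should give (5R)-2-methyl-5-(5-phenylpentyl)-5,6,7,8-tetrahydroquinolin-3-ol F4. Iodination of the pyridinolate (I2, Na2CO3, THF–H2O) can only reach C4, the sole free ring position and ortho to the hydroxyl, and should give (5R)-4-iodo-2-methyl-5-(5-phenylpentyl)-5,6,7,8-tetrahydroquinolin-3-ol F5. Ullmann-type methoxylation of the ortho-iodo pyridinol (NaOMe, CuI, DMF–MeOH, 110 °C), the reaction type that converts 5-iodovanillin into syringaldehyde, then gives 17.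

2. Step 6. The chlorophosphonium reagent or adventitious HCl may attack the nucleophilic enol ether faster than the amide is activated. The product carries two acid-labile groups and may also be degraded on isolation.

The fallback sets out from 13 and comes back at 14. It masks the alkene as its acetal while the oxazole is built. Addition of methanol to the enol ether (MeOH, catalytic pyridinium p-toluenesulfonate, rt) should give methyl N-[(5R)-5-(2,2-dimethoxyethyl)-10-phenyldecanoyl]alaninate F6. The acetal is inert to PPh3/C2Cl6/Et3N even with excess reagent and warming, so cyclodehydration should give 2-[(4R)-4-(2,2-dimethoxyethyl)-9-phenylnonyl]-5-methoxy-4-methyl-1,3-oxazole F7. Elimination of one methoxy group with Me3SiOTf and iPr2NEt (CH2Cl2, –20 °C to rt), the standard conversion of a dimethyl acetal into a methyl enol ether, then gives 14.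

3. Step 4. What may go wrong:
- The basic ylide may epimerise the alpha-branched aldehyde.
- Residual methanol or dimethyl sulfoxide in the crude ozonolysis product may quench the ylide.
- The enol ether may hydrolyse while the free acid is extracted.

The fallback sets out from 2 and comes back at 10. It places the stereocentre beta to every carbonyl group, so that it cannot epimerise, and it avoids the ring cleavage altogether. Wittig reaction of commercial methyl 5-oxopentanoate with S-ethyl 2-(triphenyl-λ5-phosphanylidene)ethanethioate (CH2Cl2, rt) should give methyl (5E)-7-(ethylsulfanyl)-7-oxohept-5-enoate F8. Copper-catalysed asymmetric conjugate addition of 2 follows (CuBr·SMe2, 1-[2-(diphenylphosphanyl)ferrocenyl]ethyl-dicyclohexylphosphane (JosiPhos ligand, enantiomer chosen for the R product), t-BuOMe, –75 °C) and should give methyl (5R)-5-[2-(ethylsulfanyl)-2-oxoethyl]-10-phenyldecanoate F9. Fukuyama reduction (Et3SiH, palladium on carbon, acetone) should give methyl (5R)-5-(2-oxoethyl)-10-phenyldecanoate F10. Acetalisation (HC(OMe)3, MeOH, catalytic pyridinium p-toluenesulfonate) should give methyl (5R)-5-(2,2-dimethoxyethyl)-10-phenyldecanoate F11. Treatment with Me3SiOTf and iPr2NEt should give methyl (5R)-5-(2-methoxyethenyl)-10-phenyldecanoate F12. Saponification (LiOH, THF–H2O, then NaH2PO4 to pH 5–6) gives 10.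

**Further compounds**
F1 | step 7 | (5R)-5-ethenyl-10-phenyldecanoic acid | C=C[C@H](CCCCCc1ccccc1)CCCC(=O)O
F2 | step 7 | methyl N-[(5R)-5-ethenyl-10-phenyldecanoyl]alaninate | C=C[C@H](CCCCCc1ccccc1)CCCC(=O)NC(C)C(=O)OC
F3 | step 7 | 2-[(4R)-4-ethenyl-9-phenylnonyl]-5-methoxy-4-methyl-1,3-oxazole | C=C[C@H](CCCCCc1ccccc1)CCCc1nc(C)c(OC)o1
F4 | step 7 | (5R)-2-methyl-5-(5-phenylpentyl)-5,6,7,8-tetrahydroquinolin-3-ol | c1c(O)c(C)nc2c1[C@H](CCCCCc1ccccc1)CCC2
F5 | step 7 | (5R)-4-iodo-2-methyl-5-(5-phenylpentyl)-5,6,7,8-tetrahydroquinolin-3-ol | Ic1c(O)c(C)nc2c1[C@H](CCCCCc1ccccc1)CCC2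
F6 | step 6 | methyl N-[(5R)-5-(2,2-dimethoxyethyl)-10-phenyldecanoyl]alaninate | COC(OC)C[C@H](CCCCCc1ccccc1)CCCC(=O)NC(C)C(=O)OC
F7 | step 6 | 2-[(4R)-4-(2,2-dimethoxyethyl)-9-phenylnonyl]-5-methoxy-4-methyl-1,3-oxazole | COC(OC)C[C@H](CCCCCc1ccccc1)CCCc1nc(C)c(OC)o1
F8 | step 4 | methyl (5E)-7-(ethylsulfanyl)-7-oxohept-5-enoate | CCSC(=O)/C=C/CCCC(=O)OC
F9 | step 4 | methyl (5R)-5-[2-(ethylsulfanyl)-2-oxoethyl]-10-phenyldecanoate | CCSC(=O)C[C@H](CCCCCc1ccccc1)CCCC(=O)OC
F10 | step 4 | methyl (5R)-5-(2-oxoethyl)-10-phenyldecanoate | O=CC[C@H](CCCCCc1ccccc1)CCCC(=O)OC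
F11 | step 4 | methyl (5R)-5-(2,2-dimethoxyethyl)-10-phenyldecanoate | COC(OC)C[C@H](CCCCCc1ccccc1)CCCC(=O)OC
F12 | step 4 | methyl (5R)-5-(2-methoxyethenyl)-10-phenyldecanoate | COC=C[C@H](CCCCCc1ccccc1)CCCC(=O)OC
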